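**Plan**

1. The retrosynthesis first cuts both interflavanyl bonds, C4–C8 and C4–C6 of the catechin ring A. This gives (+)-catechin and two molecules of one 2,3-trans-flavan-3,4-diol, so both fisetinidol units come from a single building block.
2. The diol is traced to its C4 ketone. The pyranone ring (O1, C2, C3, C4, C4a, C8a) is then cut by returning C2 from C3 to C4, which leaves a 2-aryl-3-hydroxy-2,3-dihydrobenzofuran-3-carbaldehyde. The last cut is the C2–C3 bond of that five-membered ring (carbene C–H insertion).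
3. The enabling feature: C3 (carbinol) and C4 (benzylic, ortho to O1 and para to the 7-oxygen of ring A) form a masked α-ketol. Its aryl ketone is a vinylogous carbonate, which makes the six-membered ketol the thermodynamic sink of a tertiary α-hydroxy aldehyde on the five-membered ring.
4. Forward order: benzyl aryl ether, arylacetate, diazo ester, dihydrobenzofuran ring (C–H insertion), hydroxylation and reduction, ring enlargement to the chromanone, debenzylation, carbonyl reduction, double arylation of catechin at C8 and C6.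
5. Stereochemistry: C2 from the chiral dirhodium catalyst; C3 from the ring enlargement (chelate control, trans also thermodynamic); both C4 centres from attack anti to the 3-hydroxyl on the C4 cation; the catechin centres from (+)-catechin.

Key step: step 7

Assumption: Rh2(R-PTTL)4 is taken to give the (2S) configuration at the aryl-bearing carbon of 6, as expected for related 2-(benzyloxy)aryl diazoacetates; if the sense of induction proves opposite, the mirror-image catalyst Rh2(S-PTTL)4 is used.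

**Route**

Step 1
Reactants: 1 5-(benzyloxy)-2-bromophenol; 2 3,4-bis(benzyloxy)benzyl chloride
Product: 3 4-(benzyloxy)-2-{[3,4-bis(benzyloxy)benzyl]oxy}-1-bromobenzene
Conditions: K2CO3, DMF, 60 °C
Reagents that add atoms: none
Why: Williamson ether synthesis, the phenoxide of 1 displacing the benzylic chloride of 2; no stereocentre is formed.

Step 2
Reactants: 3 4-(benzyloxy)-2-{[3,4-bis(benzyloxy)benzyl]oxy}-1-bromobenzene
Product: 4 methyl [4-(benzyloxy)-2-{[3,4-bis(benzyloxy)benzyl]oxy}phenyl]acetate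
Conditions: BrZnCH2CO2Me (from BrCH2CO2Me and Zn dust, THF), Pd2(dba)3, XPhos, THF, 60 °C
Reagents that add atoms: bromo(2-methoxy-2-oxoethyl)zinc (Reformatsky reagent), COC(=O)C[Zn]Br
Why: Negishi-type coupling of the zinc ester enolate with the aryl bromide at zerovalent palladium (acetate α-arylation) should give the arylacetate; no stereocentre is formed.

Step 3
Reactants: 4 methyl [4-(benzyloxy)-2-{[3,4-bis(benzyloxy)benzyl]oxy}phenyl]acetate
Product: 5 methyl [4-(benzyloxy)-2-{[3,4-bis(benzyloxy)benzyl]oxy}phenyl](diazo)acetate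
Conditions: 4-acetamidobenzenesulfonyl azide, DBU, MeCN, 0 °C to rt
Reagents that add atoms: 4-acetamidobenzenesulfonyl azide, CC(=O)Nc1ccc(cc1)S(=O)(=O)N=[N+]=[N-]
Why: Regitz diazo transfer from the sulfonyl azide to the benzylic ester enolate generated by DBU should give the aryldiazoacetate.

Step 4
Reactants: 5 methyl [4-(benzyloxy)-2-{[3,4-bis(benzyloxy)benzyl]oxy}phenyl](diazo)acetate
Product: 6 methyl (2S,3R)-6-(benzyloxy)-2-[3,4-bis(benzyloxy)phenyl]-2,3-dihydro-1-benzofuran-3-carboxylate (2,3-cis)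
Conditions: Rh2(R-PTTL)4 (dirhodium tetrakis[N-phthaloyl-(R)-tert-leucinate], 1 mol%), toluene, −60 °C
Reagents that add atoms: none
Why: The dirhodium carbene formed by loss of N2 inserts into the ortho O–CH2–aryl C–H bond through a five-membered transition state (intramolecular 1,5-C–H insertion of a donor/acceptor carbene), the chiral carboxylate ligands choosing one enantiotopic hydrogen and so setting C2, with the cis ester as kinetic product.

Step 5
Reactants: 6 methyl (2S,3R)-6-(benzyloxy)-2-[3,4-bis(benzyloxy)phenyl]-2,3-dihydro-1-benzofuran-3-carboxylate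
Product: 8 methyl (2R,3S)-6-(benzyloxy)-2-[3,4-bis(benzyloxy)phenyl]-3-hydroxy-2,3-dihydro-1-benzofuran-3-carboxylate, via potassium enolate 7 (not isolated)
Conditions: KN(SiMe3)2, THF, −78 °C; then 2-(phenylsulfonyl)-3-phenyloxaziridine, −78 °C; AcOH quench
Reagents that add atoms: 2-(phenylsulfonyl)-3-phenyloxaziridine, O=S(=O)(c1ccccc1)N1OC1c1ccccc1
Why: Enolate hydroxylation by oxygen transfer from the N-sulfonyloxaziridine should occur on the face of the planar enolate anti to the C2 aryl group, giving the tertiary alcohol trans to that aryl (the other C3 epimer would also converge in step 7).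

Step 6
Reactants: 8 methyl (2R,3S)-6-(benzyloxy)-2-[3,4-bis(benzyloxy)phenyl]-3-hydroxy-2,3-dihydro-1-benzofuran-3-carboxylate
Product: 9 (2R,3S)-6-(benzyloxy)-2-[3,4-bis(benzyloxy)phenyl]-3-hydroxy-2,3-dihydro-1-benzofuran-3-carbaldehyde
Conditions: i-Bu2AlH (2.2 equiv), CH2Cl2, −78 °C; aqueous Rochelle salt
Reagents that add atoms: none
Why: Ester reduction with i-Bu2AlH should stop at the aluminium hemiacetal, which is held by chelation to the neighbouring aluminium alkoxide at −78 °C and releases the aldehyde on work-up; no stereocentre is touched.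

Step 7
Reactants: 9 (2R,3S)-6-(benzyloxy)-2-[3,4-bis(benzyloxy)phenyl]-3-hydroxy-2,3-dihydro-1-benzofuran-3-carbaldehyde
Product: 10 (2R,3R)-7-(benzyloxy)-2-[3,4-bis(benzyloxy)phenyl]-3-hydroxy-2,3-dihydro-4H-chromen-4-one (7,3′,4′-tri-O-benzylfustin)
Conditions: Al(Ot-Bu)3 (0.2 equiv), toluene, 50 °C
Reagents that add atoms: none
Why: The aluminium alkoxide of the tertiary alcohol chelates the formyl oxygen, and the C2–C3 bond of the dihydrofuran ring shifts from the carbinol carbon to the formyl carbon while the carbinol carbon becomes the ketone (α-ketol or acyloin rearrangement). The closest known reactions are the ring enlargements of cyclic tertiary α-hydroxy aldehydes and ketones to 2-hydroxycycloalkanones, for example the D-homoannulation of 17-hydroxy-20-oxo steroids with aluminium alkoxides. No ring is closed by a cyclisation: the six-membered pyranone ring (O1, C2, C3, C4, C4a, C8a) arises from the five-membered ring (O1, C2, C3, C3a, C7a) by insertion of the former formyl carbon between C2 and the old C3. C2 migrates with retention, and the new carbinol centre is fixed by the syn-periplanar O–Al–O chelate, in which C2 adds to the formyl face that places the new hydroxyl trans to the C2 aryl group; the same trans isomer is also the thermodynamic one, reachable through the aluminium enediolate. The selectivity needed is migration of C2 and not of the aryl carbon C3a; it should be secured because the rearrangement is reversible and the 3-hydroxychroman-4-one, an aryl ketone conjugated with the ortho ring oxygen and the para benzyloxy group, is the most stable member of the ketol manifold, and because C2 as an α-aryloxy benzylic carbon migrates readily in an alkoxide-driven shift. The driving force is the change from a strained five-membered ring carrying an aldehyde to a six-membered ring carrying a conjugated ketone.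

Step 8
Reactants: 10 (2R,3R)-7-(benzyloxy)-2-[3,4-bis(benzyloxy)phenyl]-3-hydroxy-2,3-dihydro-4H-chromen-4-one
Product: 11 (2R,3R)-2-(3,4-dihydroxyphenyl)-3,7-dihydroxy-2,3-dihydro-4H-chromen-4-one ((2R,3R)-fustin)
Conditions: H2 (1 atm), Pd/C, EtOAc–MeOH, rt
Reagents that add atoms: none
Why: Hydrogenolysis of the three benzyl ethers over Pd/C should leave the conjugated ketone and the C2–O1 bond intact under these mild conditions; no stereocentre is touched.

Step 9
Reactants: 11 (2R,3R)-fustin
Product: 12 (2R,3S,4R)-2-(3,4-dihydroxyphenyl)-3,4-dihydro-2H-chromene-3,4,7-triol ((+)-mollisacacidin, 2,3-trans-3,4-trans)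
Conditions: NaBH4, EtOH, 0 °C to rt
Reagents that add atoms: none
Why: Borohydride reduction of the chromanone carbonyl of a 2,3-trans-dihydroflavonol should give mainly the 3,4-trans diol; the C4 configuration is immaterial because it is lost on ionisation in step 10.

Step 10
Reactants: 12 (+)-mollisacacidin (2.5 equiv); 13 (+)-catechin
Product: 16 fisetinidol-(4α→8)-catechin-(6→4α)-fisetinidol (target), via fisetinidol-(4α→8)-catechin 14 (not isolated), via fisetinidol-(4α→6)-catechin 15 (not isolated)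
Conditions: 0.1 M aqueous HCl, rt, N2; chromatography on Sephadex LH-20
Reagents that add atoms: none
Why: Acid ionises the C4 hydroxyl of 12 to a cation stabilised by the para 7-hydroxyl and the ortho ring oxygen, and C8 and C6 of the phloroglucinol ring of catechin attack it (biomimetic Friedel–Crafts condensation of a flavan-3,4-diol); each new C4 centre should arise mainly by attack anti to the 3-hydroxyl (3,4-trans), regiochemistry is not an issue because both nucleophilic positions are used, and the resorcinol-type rings of the fisetinidol units are too weakly nucleophilic to compete.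

**Compound list**

1 | 5-(benzyloxy)-2-bromophenol | Oc1cc(OCc2ccccc2)ccc1Br | starting material
2 | 3,4-bis(benzyloxy)benzyl chloride | ClCc1ccc(OCc2ccccc2)c(OCc2ccccc2)c1 | starting material
3 | 4-(benzyloxy)-2-{[3,4-bis(benzyloxy)benzyl]oxy}-1-bromobenzene | Brc1ccc(OCc2ccccc2)cc1OCc1ccc(OCc2ccccc2)c(OCc2ccccc2)c1 | intermediate
4 | methyl [4-(benzyloxy)-2-{[3,4-bis(benzyloxy)benzyl]oxy}phenyl]acetate | COC(=O)Cc1ccc(OCc2ccccc2)cc1OCc1ccc(OCc2ccccc2)c(OCc2ccccc2)c1 | intermediate
5 | methyl [4-(benzyloxy)-2-{[3,4-bis(benzyloxy)benzyl]oxy}phenyl](diazo)acetate | COC(=O)C(=[N+]=[N-])c1ccc(OCc2ccccc2)cc1OCc1ccc(OCc2ccccc2)c(OCc2ccccc2)c1 | intermediate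
6 | methyl (2S,3R)-6-(benzyloxy)-2-[3,4-bis(benzyloxy)phenyl]-2,3-dihydro-1-benzofuran-3-carboxylate (ester cis to the C2 aryl) | COC(=O)[C@@H]1c2ccc(OCc3ccccc3)cc2O[C@@H]1c1ccc(OCc2ccccc2)c(OCc2ccccc2)c1 | intermediate
7 | potassium enolate of 6 (C2 configuration unchanged, C3 planar) | [K+].COC([O-])=C1c2ccc(OCc3ccccc3)cc2O[C@@H]1c1ccc(OCc2ccccc2)c(OCc2ccccc2)c1 | intermediate
8 | methyl (2R,3S)-6-(benzyloxy)-2-[3,4-bis(benzyloxy)phenyl]-3-hydroxy-2,3-dihydro-1-benzofuran-3-carboxylate (hydroxyl trans to the C2 aryl) | COC(=O)[C@]1(O)c2ccc(OCc3ccccc3)cc2O[C@@H]1c1ccc(OCc2ccccc2)c(OCc2ccccc2)c1 | intermediate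
9 | (2R,3S)-6-(benzyloxy)-2-[3,4-bis(benzyloxy)phenyl]-3-hydroxy-2,3-dihydro-1-benzofuran-3-carbaldehyde | O=C[C@]1(O)c2ccc(OCc3ccccc3)cc2O[C@@H]1c1ccc(OCc2ccccc2)c(OCc2ccccc2)c1 | intermediate
10 | (2R,3R)-7-(benzyloxy)-2-[3,4-bis(benzyloxy)phenyl]-3-hydroxy-2,3-dihydro-4H-chromen-4-one (7,3′,4′-tri-O-benzylfustin, 2,3-trans) | O=C1c2ccc(OCc3ccccc3)cc2O[C@H](c2ccc(OCc3ccccc3)c(OCc3ccccc3)c2)[C@H]1O | intermediate
11 | (2R,3R)-2-(3,4-dihydroxyphenyl)-3,7-dihydroxy-2,3-dihydro-4H-chromen-4-one ((2R,3R)-fustin) | O=C1c2ccc(O)cc2O[C@H](c2ccc(O)c(O)c2)[C@H]1O | intermediate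
12 | (2R,3S,4R)-2-(3,4-dihydroxyphenyl)-3,4-dihydro-2H-chromene-3,4,7-triol ((+)-mollisacacidin) | Oc1ccc2c(c1)O[C@H](c1ccc(O)c(O)c1)[C@@H](O)[C@@H]2O | intermediate
13 | (+)-catechin, (2R,3S)-2-(3,4-dihydroxyphenyl)-3,4-dihydro-2H-chromene-3,5,7-triol | Oc1cc(O)c2c(c1)O[C@H](c1ccc(O)c(O)c1)[C@@H](O)C2 | starting material
14 | fisetinidol-(4α→8)-catechin: (+)-catechin carrying at C8 a (2R,3S,4S)-fisetinidol-4-yl unit (2,3-trans-3,4-trans) | c1c(O)c2c(c([C@@H]3c4ccc(O)cc4O[C@H](c4ccc(O)c(O)c4)[C@H]3O)c1O)O[C@H](c1ccc(O)c(O)c1)[C@@H](O)C2 | intermediate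
15 | fisetinidol-(4α→6)-catechin: (+)-catechin carrying at C6 a (2R,3S,4S)-fisetinidol-4-yl unit (2,3-trans-3,4-trans) | Oc1ccc2c(c1)O[C@H](c1ccc(O)c(O)c1)[C@@H](O)[C@@H]2c1c(O)c2c(cc1O)O[C@H](c1ccc(O)c(O)c1)[C@@H](O)C2 | intermediate
16 | fisetinidol-(4α→8)-catechin-(6→4α)-fisetinidol: (2R,3S)-catechin carrying (2R,3S,4S)-2-(3,4-dihydroxyphenyl)-3,7-dihydroxy-3,4-dihydro-2H-chromen-4-yl units at C6 and C8, each 2,3-trans-3,4-trans | Oc1ccc2c(c1)O[C@H](c1ccc(O)c(O)c1)[C@@H](O)[C@@H]2c1c(O)c2c(c([C@@H]3c4ccc(O)cc4O[C@H](c4ccc(O)c(O)c4)[C@H]3O)c1O)O[C@H](c1ccc(O)c(O)c1)[C@@H](O)C2 | target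

**Step count and risks**

Total step count: 10. Longest linear sequence: 10 steps (1 to 16; 2 and 13 are purchased).

The three steps most likely to fail:

First, step 7. The aryl carbon C3a may shift in place of C2, and the transient chroman-3-one could then enolise toward C2 and erode its configuration. The tertiary benzylic alcohol may also dehydrate to the aromatic benzofuran, or the aldehyde may undergo intermolecular hydride transfer at aluminium.

The fallback sets out from 6 and returns at 10, using a different ring enlargement, a 1,2-aryl shift through a phenonium ion: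
- 6 would be epimerised at C3 (NaOMe, MeOH) to the trans ester F1.
- F1 would be reduced (LiAlH4, THF, 0 °C) to the trans primary alcohol F2.
- F2 would be converted with Tf2O and 2,6-lutidine (CH2Cl2, −78 °C) into the triflate F3, which is not isolated.
- The ring A carbon C3a (para to the benzyloxy group, ortho to the ring oxygen) should assist ionisation of F3. Water (aqueous NaHCO3–acetone) should open the phenonium ion at the ring carbon, anti to the bridging aryl. This enlarges the ring and should give 7,3′,4′-tri-O-benzylfisetinidol F4 with the 2,3-trans arrangement.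
- Benzylic oxidation at C4 (DDQ, CH2Cl2–H2O) would give the 4-ol F5, and MnO2 would then give 10.

Second, step 10. Facial selectivity at the planar C4 cation may be poor (3,4-cis linkages), and the one-pot double condensation may under- or over-substitute statistically.

The fallback sets out from 10 and 13 and returns at 16, using benzyl-protected partners, a Lewis acid at low temperature and neighbouring-group control:
- 10 would be reduced (NaBH4) to the tri-O-benzyl 3,4-trans diol F6 and acetylated (Ac2O, pyridine) to the 3,4-diacetate F7.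
- 13 would be benzylated (BnBr, K2CO3, DMF) to 5,7,3′,4′-tetra-O-benzylcatechin F8.
- BF3·OEt2 (CH2Cl2, −78 to 0 °C) would ionise the 4-acetate of F7 with participation of the 3-acetate. The bridged acyloxonium ion should be opened by C8 and then C6 of F8 from the face anti to the 3-oxygen, giving the deca-O-benzyl trimer diacetate F9.
- Methanolysis (K2CO3, MeOH–THF) would give the deca-O-benzyl trimer F10, and hydrogenolysis (H2, Pd(OH)2/C) would give 16.

Third, step 5. The enolate may ring-open by β-elimination of the ring oxygen, or oxygen transfer to the hindered tetrasubstituted enolate may be slow, with competing oxidation to the benzofuran.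

The fallback sets out from 6 and returns at 9, moving the oxidation to the aldehyde level (Rubottom oxidation):
- 6 would be reduced (i-Bu2AlH, 1.1 equiv, −78 °C) to the aldehyde F11; its C3 configuration is of no consequence.
- F11 would be converted (TBSOTf, Et3N) into the exocyclic silyl enol ether F12.
- Epoxidation with dimethyldioxirane anti to the C2 aryl group, followed by silyl migration, should give the α-silyloxy aldehyde F13.
- Desilylation (HF·pyridine) would give 9.

**Further compounds**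

F1 | step 7 | methyl (2S,3S)-6-(benzyloxy)-2-[3,4-bis(benzyloxy)phenyl]-2,3-dihydro-1-benzofuran-3-carboxylate (2,3-trans) | COC(=O)[C@H]1c2ccc(OCc3ccccc3)cc2O[C@@H]1c1ccc(OCc2ccccc2)c(OCc2ccccc2)c1
F2 | step 7 | [(2S,3R)-6-(benzyloxy)-2-[3,4-bis(benzyloxy)phenyl]-2,3-dihydro-1-benzofuran-3-yl]methanol (2,3-trans) | OC[C@H]1c2ccc(OCc3ccccc3)cc2O[C@@H]1c1ccc(OCc2ccccc2)c(OCc2ccccc2)c1
F3 | step 7 | trifluoromethanesulfonate of F2 (not isolated) | O=S(=O)(OC[C@H]1c2ccc(OCc3ccccc3)cc2O[C@@H]1c1ccc(OCc2ccccc2)c(OCc2ccccc2)c1)C(F)(F)F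
F4 | step 7 | (2R,3S)-7-(benzyloxy)-2-[3,4-bis(benzyloxy)phenyl]-3,4-dihydro-2H-chromen-3-ol (7,3′,4′-tri-O-benzylfisetinidol) | C(c1ccccc1)Oc1ccc2c(c1)O[C@H](c1ccc(OCc3ccccc3)c(OCc3ccccc3)c1)[C@@H](O)C2
F5 | step 7 | (2R,3S)-7-(benzyloxy)-2-[3,4-bis(benzyloxy)phenyl]-3,4-dihydro-2H-chromene-3,4-diol, mixture of C4 epimers | C(c1ccccc1)Oc1ccc2c(c1)O[C@H](c1ccc(OCc3ccccc3)c(OCc3ccccc3)c1)[C@@H](O)C2O
F6 | step 10 | (2R,3S,4R)-7-(benzyloxy)-2-[3,4-bis(benzyloxy)phenyl]-3,4-dihydro-2H-chromene-3,4-diol (2,3-trans-3,4-trans) | C(c1ccccc1)Oc1ccc2c(c1)O[C@H](c1ccc(OCc3ccccc3)c(OCc3ccccc3)c1)[C@@H](O)[C@@H]2O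
F7 | step 10 | 3,4-di-O-acetate of F6 (configuration unchanged) | C(c1ccccc1)Oc1ccc2c(c1)O[C@H](c1ccc(OCc3ccccc3)c(OCc3ccccc3)c1)[C@@H](OC(C)=O)[C@@H]2OC(C)=O
F8 | step 10 | 5,7,3′,4′-tetra-O-benzyl-(+)-catechin | C(c1ccccc1)Oc1cc(OCc2ccccc2)c2c(c1)O[C@H](c1ccc(OCc3ccccc3)c(OCc3ccccc3)c1)[C@@H](O)C2
F9 | step 10 | deca-O-benzyl ether of 16 carrying an acetate on the 3-oxygen of each fisetinidol unit | c5ccccc5COc1ccc2c(c1)O[C@H](c1ccc(OCc5ccccc5)c(OCc5ccccc5)c1)[C@@H](OC(C)=O)[C@@H]2c1c(OCc5ccccc5)c2c(c([C@@H]3c4ccc(OCc5ccccc5)cc4O[C@H](c4ccc(OCc5ccccc5)c(OCc5ccccc5)c4)[C@H]3OC(C)=O)c1OCc5ccccc5)O[C@H](c1ccc(OCc5ccccc5)c(OCc5ccccc5)c1)[C@@H](O)C2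
F10 | step 10 | deca-O-benzyl ether of 16 (all phenols benzylated, three free 3-hydroxyls) | c5ccccc5COc1ccc2c(c1)O[C@H](c1ccc(OCc5ccccc5)c(OCc5ccccc5)c1)[C@@H](O)[C@@H]2c1c(OCc5ccccc5)c2c(c([C@@H]3c4ccc(OCc5ccccc5)cc4O[C@H](c4ccc(OCc5ccccc5)c(OCc5ccccc5)c4)[C@H]3O)c1OCc5ccccc5)O[C@H](c1ccc(OCc5ccccc5)c(OCc5ccccc5)c1)[C@@H](O)C2
F11 | step 5 | (2S)-6-(benzyloxy)-2-[3,4-bis(benzyloxy)phenyl]-2,3-dihydro-1-benzofuran-3-carbaldehyde, mixture of C3 epimers | O=CC1c2ccc(OCc3ccccc3)cc2O[C@@H]1c1ccc(OCc2ccccc2)c(OCc2ccccc2)c1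
F12 | step 5 | (2R)-6-(benzyloxy)-2-[3,4-bis(benzyloxy)phenyl]-3-{[(tert-butyldimethylsilyl)oxy]methylidene}-2,3-dihydro-1-benzofuran, alkene geometry not defined | CC(C)(C)[Si](C)(C)OC=C1c2ccc(OCc3ccccc3)cc2O[C@@H]1c1ccc(OCc2ccccc2)c(OCc2ccccc2)c1
F13 | step 5 | (2R,3S)-6-(benzyloxy)-2-[3,4-bis(benzyloxy)phenyl]-3-[(tert-butyldimethylsilyl)oxy]-2,3-dihydro-1-benzofuran-3-carbaldehyde | O=C[C@]1(O[Si](C)(C)C(C)(C)C)c2ccc(OCc3ccccc3)cc2O[C@@H]1c1ccc(OCc2ccccc2)c(OCc2ccccc2)c1
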